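**The charge.** This flask got less partner than Wednesday's run, 1.00 equiv against 2 equiv, half of it, with substrate and initiator charged as before.

common to all: substrate 0.20 M; initiator 3 mol%

| run | partner | remark | time |
|---|---|---|---|
| Wednesday's | 2 equiv | run made earlier |  |
| flask | 1.00 equiv |  | 80 min |

Wednesday's run (percent of the substrate charged)

| time / min | substrate / % | product / % |
|---|---|---|
| 2.00 | 100.4 | 0 |
| 3.00 | 96.2 | 2.9 |
| 4.00 | 97.4 | 1.5 |
| 6.00 | 94.5 | 4.5 |
| 10.0 | 94.6 | 5.0 |
| 15.0 | 93.0 | 7.8 |
| 25.0 | 87.4 | 16.5 |

(each reading ± 1 percentage point)

- what is said of by-product includes idle adduct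
- reactions considered so far: initiator -> 2 initiating radical; substrate + initiating radical -> capped initiator + first chain carrier; partner + first chain carrier -> product + second chain carrier; substrate + second chain carrier -> by-product + first chain carrier; first chain carrier -> ended carrier; 2 second chain carrier -> ended chains; partner + by-product <-> idle adduct
- the earlier runs do not show how much of partner is bound; that part of a forecast is a guess

1. part of the substrate that has reacted at 80 min
2. share of the unused partner that is free and not bound as idle adduct, at 80 min

**Odd readings.** At 25.0 min, Wednesday's run showed more product, 16.5%, than the fall in substrate, 12.6%. A turn of the chain takes one substrate and gives one product, so the two readings should count the same turns. But at 10.0 min the product, 5.0%, stood below the loss, 5.40%. The gap changed sign, so I took it for scatter and averaged the two readings at 25.0 min, which gave 14.5%.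

**My reckoning.** I let [substrate] fall at k[substrate], so that the share left is exp(−k·t). This k is the share of the remaining substrate lost per minute, a pseudo-first-order constant, and Wednesday's run gave 0.00629 min⁻¹. Holding k for this flask, which was an untested guess about the partner, I reckoned 39.5% reacted at 80 min. The readings do not show how much partner is bound, so I reckoned no free share.

**The result.** The forecast gave 30% reacted and 75% free: “Halving the partner should lower the rate somewhat”. The flask gave 34.0% reacted and 77.0% free.

    initiator → 2 initiating radical (k = 0.00120 min⁻¹)
    substrate + initiating radical → capped initiator + first chain carrier (k = 1.20 × 10⁵ L mol⁻¹ s⁻¹)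
    partner + first chain carrier → product + second chain carrier (k = 2.30 × 10⁵ L mol⁻¹ min⁻¹)
    substrate + second chain carrier → by-product + first chain carrier (k = 4.40 × 10⁵ L mol⁻¹ min⁻¹)
    first chain carrier → ended carrier (k = 220 min⁻¹)
    2 second chain carrier → ended chains (k = 5.00 × 10⁸ L mol⁻¹ s⁻¹)
    partner + by-product ⇌ idle adduct, settled at all times (K = 8.20 L mol⁻¹)

**Using k.** At Wednesday's last reading time, cutting the partner to 1.00 equiv moved the reacted part, scatter aside, from 14.2% to 12.6%. Read back through the same exponential, this flask's result is a k of 0.00519 min⁻¹, lower than Wednesday's 0.00629 min⁻¹. For the neighbouring flask with 2.50 equiv of partner, Wednesday's k again reckons 39.5% at 80 min, and that flask gave 39.1%.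

Readings and results are calculated for an exercise; the scatter is artificial.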